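**Retrosynthetic overview**

- The target is reached from an 8-hydroxy-4,5-epoxy-germacr-1(10)-en-12,6-olide by lactone α-methylenation, O8 isovalerylation, removal of the C14 protecting group and MnO2 oxidation of the allylic C14 alcohol.
- Key disconnection C7–C8: C7 is the β-carbon of the 12,6-γ-lactone and its ring neighbour C8 carries oxygen. A ketyl radical at C8 can therefore add to a C7=C11 butenolide, closing the ten-membered carbocycle and setting C7 and C8 next to the already fixed C6.
- The butenolide comes from Felkin–Anh addition of lithium ethyl propiolate to the C6 epoxy aldehyde, semihydrogenation and lactonisation.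
- The ring-cis C1=C10 olefin comes from an E-selective Horner–Wadsworth–Emmons reaction of the C1 aldehyde with an α-(2-silyloxyethyl)phosphonoacetate. The ester becomes C14 and the silyloxyethyl arm becomes C9–C8.
- C4 and C5 come from Sharpless epoxidation of nerol. Ring order: oxirane, then butenolide, then ten-membered ring.

Key step: step 14

Remark on the chemistry: germacranolide numbering is used throughout (C1=C10 olefin, C4–C5 epoxide, oxygen on C6 and C8, lactone carbons C11–C13, C14 on C10, C15 on C4); C8 is carried as a silyl-protected primary alcohol and oxidised under neutral conditions just before the key step, and C14 as a 4-methoxybenzyl (PMB) ether, so that no acid meets the trisubstituted epoxide and no late desilylation has to be selective.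

**Route**

Step 1
Reactants: 1 triethyl phosphonoacetate; 2 tert-butyl(2-iodoethoxy)dimethylsilane
Product: 3 ethyl 4-(tert-butyldimethylsilyloxy)-2-(diethoxyphosphoryl)butanoate (racemic)
Conditions: NaH, 1 (1.5 equiv), DMSO/THF, 0 °C → rt; then 2, 50 °C
Reagents that add atoms: none
Why: SN2 C-alkylation of the sodium phosphonoacetate by a primary iodide, with excess 1 to suppress dialkylation; the new stereocentre is irrelevant because it becomes sp2 in step 5.

Step 2
Reactants: 4 nerol
Product: 5 [(2S,3R)-3-methyl-3-(4-methylpent-3-en-1-yl)oxiran-2-yl]methanol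
Conditions: Ti(OiPr)4 (cat.), L-(+)-diethyl tartrate (cat.), t-BuOOH, 4 Å MS, CH2Cl2, −20 °C
Reagents that add atoms: tert-butyl hydroperoxide CC(C)(C)OO
Why: Sharpless asymmetric epoxidation, in which the titanium tartrate from L-(+)-diethyl tartrate delivers oxygen to the face of the Z-allylic alcohol that gives the (2S,3R)-epoxide; this sets C4 (R) and C5 (S), and the cis relation of C3 and C6 on the oxirane comes from the Z olefin.

Step 3
Reactants: 5 epoxy alcohol
Product: 6 triethyl{[(2S,3R)-3-methyl-3-(4-methylpent-3-en-1-yl)oxiran-2-yl]methoxy}silane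
Conditions: Et3SiCl, imidazole, CH2Cl2, 0 °C
Reagents that add atoms: chlorotriethylsilane CC[Si](Cl)(CC)CC
Why: standard silylation of a primary alcohol; the triethylsilyl ether can later be removed without touching the tert-butyldimethylsilyl ether on O8.

Step 4
Reactants: 6 silyl ether
Product: 8 3-[(2R,3S)-2-methyl-3-(triethylsilyloxymethyl)oxiran-2-yl]propanal, via ozonide 7 (not isolated)
Conditions: O3, CH2Cl2, −78 °C; PPh3, −78 °C → rt
Reagents that add atoms: ozone [O-][O+]=O
Why: ozonolysis with reductive work-up of the only C=C bond in 6, which unveils C1 as the aldehyde and loses acetone.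

Step 5
Reactants: 8 aldehyde; 3 phosphonate
Product: 9 ethyl (2E)-2-[2-(tert-butyldimethylsilyloxy)ethyl]-5-[(2R,3S)-2-methyl-3-(triethylsilyloxymethyl)oxiran-2-yl]pent-2-enoate
Conditions: 3, NaH, THF, 0 °C; then 8, 0 °C → rt
Reagents that add atoms: none
Why: Horner–Wadsworth–Emmons olefination, which with the sodium phosphonate should favour the E enoate (ester trans to C2) and so place C9 cis to C2, the ring-cis geometry of C1=C10; any Z isomer is removed by chromatography.

Step 6
Reactants: 9 enoate
Product: 10 (2E)-2-[2-(tert-butyldimethylsilyloxy)ethyl]-5-[(2R,3S)-2-methyl-3-(triethylsilyloxymethyl)oxiran-2-yl]pent-2-en-1-ol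
Conditions: i-Bu2AlH, CH2Cl2, −78 °C; aq. potassium sodium tartrate
Reagents that add atoms: none
Why: 1,2-reduction of the conjugated ester to the allylic C14 alcohol at a temperature at which the silyl ethers and the epoxide are not attacked.

Step 7
Reactants: 10 allylic alcohol
Product: 11 4-methoxybenzyl ether of 10 at O14 (E olefin and epoxide unchanged)
Conditions: NaH, 4-methoxybenzyl chloride, Bu4NI (cat.), THF/DMF, 0 °C → rt
Reagents that add atoms: 4-methoxybenzyl chloride COc1ccc(CCl)cc1
Why: Williamson etherification of the allylic alkoxide; the PMB ether is inert to fluoride, SmI2 and enolate chemistry and is removed oxidatively at the end.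

Step 8
Reactants: 11 fully protected triol
Product: 12 [(2S,3R)-3-{(3E)-6-(tert-butyldimethylsilyloxy)-4-[(4-methoxybenzyloxy)methyl]hex-3-en-1-yl}-3-methyloxiran-2-yl]methanol
Conditions: HF·pyridine, pyridine, THF, 0 °C
Reagents that add atoms: none
Why: selective desilylation, since under buffered HF·pyridine a primary triethylsilyl ether is cleaved much faster than the primary tert-butyldimethylsilyl ether on O8.

Step 9
Reactants: 12 epoxy alcohol
Product: 13 (2R,3R)-3-{(3E)-6-(tert-butyldimethylsilyloxy)-4-[(4-methoxybenzyloxy)methyl]hex-3-en-1-yl}-3-methyloxirane-2-carbaldehyde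
Conditions: Dess–Martin periodinane, NaHCO3, CH2Cl2, 0 °C → rt
Reagents that add atoms: none
Why: Dess–Martin oxidation under buffered conditions gives the α,β-epoxy aldehyde (C6) without epoxide opening or epimerisation at C5; it is used crude.

Step 10
Reactants: 13 epoxy aldehyde; 14 ethyl propiolate
Product: 15 ethyl (4S)-4-hydroxy-4-[(2S,3R)-3-{(3E)-6-(tert-butyldimethylsilyloxy)-4-[(4-methoxybenzyloxy)methyl]hex-3-en-1-yl}-3-methyloxiran-2-yl]but-2-ynoate
Conditions: 14, LiN(SiMe3)2, THF, −78 °C; then 13, −78 °C; AcOH, −78 °C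
Reagents that add atoms: none
Why: 1,2-addition of lithium ethyl propiolate to the aldehyde; C6 is set by Felkin–Anh control, the acetylide arriving anti to the C5–O bond of the epoxide and past H5, reinforced by the cis substituent on C4, which should give the 6S carbinol (C5–O and C6–O erythro).

Step 11
Reactants: 15 hydroxy ynoate
Product: 17 (5S)-5-[(2S,3R)-3-{(3E)-6-(tert-butyldimethylsilyloxy)-4-[(4-methoxybenzyloxy)methyl]hex-3-en-1-yl}-3-methyloxiran-2-yl]furan-2(5H)-one, via hydroxy enoate 16 (not isolated)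
Conditions: H2 (1 atm), Pd on CaCO3 poisoned with Pb(OAc)2, quinoline, EtOAc, rt; then PPTS (cat.), CH2Cl2, rt
Reagents that add atoms: none
Why: Lindlar semihydrogenation adds H2 syn to the ynoate only, and the Z γ-hydroxy enoate lactonises to the butenolide with loss of ethanol; C6 is not touched.

Step 12
Reactants: 17 butenolide silyl ether
Product: 18 (5S)-5-[(2S,3R)-3-{(3E)-6-hydroxy-4-[(4-methoxybenzyloxy)methyl]hex-3-en-1-yl}-3-methyloxiran-2-yl]furan-2(5H)-one
Conditions: HF·pyridine, pyridine, THF, 0 °C → rt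
Reagents that add atoms: none
Why: fluoride cleavage of the only silyl ether left; buffered HF·pyridine spares the epoxide, the butenolide and the PMB ether.

Step 13
Reactants: 18 C8 alcohol
Product: 19 (3E)-3-[(4-methoxybenzyloxy)methyl]-6-{(2R,3S)-2-methyl-3-[(2S)-5-oxo-2,5-dihydrofuran-2-yl]oxiran-2-yl}hex-3-enal
Conditions: Dess–Martin periodinane, NaHCO3, CH2Cl2, 0 °C
Reagents that add atoms: none
Why: Dess–Martin oxidation under buffered conditions gives the β,γ-unsaturated C8 aldehyde without migration of C1=C10 into conjugation; it is used at once without chromatography.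

Step 14
Reactants: 19 epoxy butenolide C8 aldehyde
Product: 21 (4R,5S,6S,7R,8R)-4,5-epoxy-8-hydroxy-14-(4-methoxybenzyloxy)germacr-1(10)-en-12,6-olide (C2 and C9 cis on C1=C10), via samarium alkoxide enolate 20 (not isolated)
Conditions: SmI2 (2.5 equiv, added over 4 h), t-BuOH (2 equiv), THF (2 mM), −40 → 0 °C; aq. NH4Cl
Reagents that add atoms: none
Why: Proposed new method: SmI2 donates one electron to the C8 aldehyde, the O-samarium ketyl radical attacks C7, the β-carbon of the butenolide, in a 10-exo-trig closure (C11 stays outside the new ring), and a second electron converts the C11 radical into the trivalent samarium enolate 20, which t-BuOH and the work-up protonate. The closest known reaction type is the SmI2 ketyl–olefin coupling of aldehydes with acrylates, crotonates and unsaturated lactones, which is established between molecules and for rings of five to eight members but not for a ten-membered carbocycle. The closure is helped by the two cis elements of the tether (cis-epoxide C4–C5 and ring-cis C1=C10), by slow addition of SmI2 to a 2 mM solution, which keeps pinacol coupling and over-reduction of the ketyl slow, and by the reversible ketyl formation that the absence of a phosphoramide allows. C7 should be set by the planar butenolide, bond formation on the face away from C5 giving the trans-fused lactone with the C5–C6 and C7–C8 bonds staggered, whereas the other face would force these bonds to eclipse over the lactone. C8 should be set by a seven-membered chelate of samarium between the ketyl oxygen and the lactone carbonyl, open because no strong donor ligand is present: it holds O8 over the C11–C12 side of the lactone while C9 has to point toward C6 to complete the ring, so H8 lies outside and the 8R alkoxide results. The step needs the aldehyde to be reduced before the butenolide, whose radical anion would break the C6–O bond and open the epoxide, and this rests on the much easier reduction of an aliphatic aldehyde by SmI2 in THF at low temperature.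

Step 15
Reactants: 21 hydroxy lactone
Product: 22 8-O-triethylsilyl ether of 21 (configuration unchanged)
Conditions: Et3SiCl, imidazole, DMAP (cat.), DMF, 0 °C → rt
Reagents that add atoms: chlorotriethylsilane CC[Si](Cl)(CC)CC
Why: silylation of the secondary C8 alcohol; it prevents formation in step 16 of a C8 alkoxide, which is cis to C11 and could attack the lactone carbonyl (translactonisation to the 12,8-olide).

Step 16
Reactants: 22 silyl-protected lactone
Product: 24 11-(dimethylaminomethyl) derivative of 22 (C11 epimers), via lithium enolate 23 (not isolated)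
Conditions: LiN(i-Pr)2, THF, −78 °C; dimethyl(methylidene)ammonium iodide, −78 → 0 °C
Reagents that add atoms: dimethyl(methylidene)ammonium iodide C=[N+](C)C.[I-]
Why: kinetic lithium enolate of the γ-lactone (the only enolisable carbonyl) and Mannich reaction with Eschenmoser's salt at C11; the configuration at C11 is of no consequence.

Step 17
Reactants: 24 Mannich base
Product: 26 11(13)-methylene lactone with O8 triethylsilyl ether and O14 PMB ether, via ammonium iodide 25 (not isolated)
Conditions: MeI, THF, rt; then aq. NaHCO3, EtOAc, rt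
Reagents that add atoms: none
Why: exhaustive N-methylation and base-induced β-elimination of trimethylamine (Hofmann-type, E1cB) give the exocyclic C11=C13 methylene; C7 is not enolisable and stays as set.

Step 18
Reactants: 26 silyl ether
Product: 27 (4R,5S,6S,7R,8R)-4,5-epoxy-8-hydroxy-14-(4-methoxybenzyloxy)germacra-1(10),11(13)-dien-12,6-olide
Conditions: HF·pyridine, pyridine, THF, 0 °C
Reagents that add atoms: none
Why: fluoride cleavage of the only silyl ether; the PMB ether, the epoxide and the α-methylene lactone are stable to buffered HF·pyridine.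

Step 19
Reactants: 27 C8 alcohol
Product: 28 (4R,5S,6S,7R,8R)-4,5-epoxy-14-(4-methoxybenzyloxy)-8-(3-methylbutanoyloxy)germacra-1(10),11(13)-dien-12,6-olide
Conditions: (i-BuCO)2O, DMAP (cat.), pyridine, CH2Cl2, 0 °C → rt
Reagents that add atoms: 3-methylbutanoic anhydride CC(C)CC(=O)OC(=O)CC(C)C
Why: DMAP-catalysed acyl transfer to the secondary alcohol; C14 is still protected, so no hemiacetal between O8 and a C14 aldehyde can interfere.

Step 20
Reactants: 28 PMB ether
Product: 29 (4R,5S,6S,7R,8R)-4,5-epoxy-14-hydroxy-8-(3-methylbutanoyloxy)germacra-1(10),11(13)-dien-12,6-olide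
Conditions: DDQ, CH2Cl2/pH 7 phosphate buffer, 0 °C
Reagents that add atoms: none
Why: oxidative cleavage of the PMB ether by DDQ (hydride abstraction, then hydrolysis of the oxocarbenium ion) under neutral conditions that leave the ester, the epoxide and the α-methylene lactone alone.

Step 21
Reactants: 29 allylic alcohol
Product: 30 CNP0260081.1, (4R,5S,6S,7R,8R)-4,5-epoxy-8-(3-methylbutanoyloxy)-14-oxogermacra-1(10),11(13)-dien-12,6-olide (C2 and C9 cis on C1=C10)
Conditions: MnO2, CH2Cl2, rt
Reagents that add atoms: none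
Why: MnO2 oxidises only the allylic primary alcohol to the enal and does not isomerise the C1=C10 bond.

**Compound list**

1 | triethyl phosphonoacetate | CCOC(=O)CP(=O)(OCC)OCC | starting material
2 | tert-butyl(2-iodoethoxy)dimethylsilane | CC(C)(C)[Si](C)(C)OCCI | starting material
3 | ethyl 4-(tert-butyldimethylsilyloxy)-2-(diethoxyphosphoryl)butanoate (racemic) | CCOC(=O)C(CCO[Si](C)(C)C(C)(C)C)P(=O)(OCC)OCC | intermediate
4 | nerol | CC(C)=CCC/C(C)=C\CO | starting material
5 | [(2S,3R)-3-methyl-3-(4-methylpent-3-en-1-yl)oxiran-2-yl]methanol | CC(C)=CCC[C@@]1(C)O[C@H]1CO | intermediate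
6 | triethyl{[(2S,3R)-3-methyl-3-(4-methylpent-3-en-1-yl)oxiran-2-yl]methoxy}silane | CC(C)=CCC[C@@]1(C)O[C@H]1CO[Si](CC)(CC)CC | intermediate
7 | ozonide of 6 (3,3-dimethyl-1,2,4-trioxolane, formed in the flask) | CC1(C)OOC(CC[C@@]2(C)O[C@H]2CO[Si](CC)(CC)CC)O1 | intermediate
8 | 3-[(2R,3S)-2-methyl-3-(triethylsilyloxymethyl)oxiran-2-yl]propanal | O=CCC[C@@]1(C)O[C@H]1CO[Si](CC)(CC)CC | intermediate
9 | ethyl (2E)-2-[2-(tert-butyldimethylsilyloxy)ethyl]-5-[(2R,3S)-2-methyl-3-(triethylsilyloxymethyl)oxiran-2-yl]pent-2-enoate | CC(C)(C)[Si](C)(C)OCC/C(C(=O)OCC)=C\CC[C@@]1(C)O[C@H]1CO[Si](CC)(CC)CC | intermediate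
10 | (2E)-2-[2-(tert-butyldimethylsilyloxy)ethyl]-5-[(2R,3S)-2-methyl-3-(triethylsilyloxymethyl)oxiran-2-yl]pent-2-en-1-ol | CC(C)(C)[Si](C)(C)OCC/C(CO)=C\CC[C@@]1(C)O[C@H]1CO[Si](CC)(CC)CC | intermediate
11 | O14 4-methoxybenzyl ether of 10 | CC(C)(C)[Si](C)(C)OCC/C(COCc1ccc(OC)cc1)=C\CC[C@@]1(C)O[C@H]1CO[Si](CC)(CC)CC | intermediate
12 | [(2S,3R)-3-{(3E)-6-(tert-butyldimethylsilyloxy)-4-[(4-methoxybenzyloxy)methyl]hex-3-en-1-yl}-3-methyloxiran-2-yl]methanol | CC(C)(C)[Si](C)(C)OCC/C(COCc1ccc(OC)cc1)=C\CC[C@@]1(C)O[C@H]1CO | intermediate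
13 | (2R,3R)-3-{(3E)-6-(tert-butyldimethylsilyloxy)-4-[(4-methoxybenzyloxy)methyl]hex-3-en-1-yl}-3-methyloxirane-2-carbaldehyde | CC(C)(C)[Si](C)(C)OCC/C(COCc1ccc(OC)cc1)=C\CC[C@@]1(C)O[C@H]1C=O | intermediate
14 | ethyl propiolate | C#CC(=O)OCC | starting material
15 | ethyl (4S)-4-hydroxy-4-[(2S,3R)-3-{(3E)-6-(tert-butyldimethylsilyloxy)-4-[(4-methoxybenzyloxy)methyl]hex-3-en-1-yl}-3-methyloxiran-2-yl]but-2-ynoate | CC(C)(C)[Si](C)(C)OCC/C(COCc1ccc(OC)cc1)=C\CC[C@@]1(C)O[C@H]1[C@H](C#CC(=O)OCC)O | intermediate
16 | ethyl (2Z,4S)-4-hydroxy-but-2-enoate corresponding to 15 (formed in the flask) | CC(C)(C)[Si](C)(C)OCC/C(COCc1ccc(OC)cc1)=C\CC[C@@]1(C)O[C@H]1[C@H](/C=C\C(=O)OCC)O | intermediate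
17 | (5S)-5-[(2S,3R)-3-{(3E)-6-(tert-butyldimethylsilyloxy)-4-[(4-methoxybenzyloxy)methyl]hex-3-en-1-yl}-3-methyloxiran-2-yl]furan-2(5H)-one | CC(C)(C)[Si](C)(C)OCC/C(COCc1ccc(OC)cc1)=C\CC[C@@]1(C)O[C@H]1[C@H]2OC(=O)C=C2 | intermediate
18 | (5S)-5-[(2S,3R)-3-{(3E)-6-hydroxy-4-[(4-methoxybenzyloxy)methyl]hex-3-en-1-yl}-3-methyloxiran-2-yl]furan-2(5H)-one | OCC/C(COCc1ccc(OC)cc1)=C\CC[C@@]1(C)O[C@H]1[C@H]2OC(=O)C=C2 | intermediate
19 | (3E)-3-[(4-methoxybenzyloxy)methyl]-6-{(2R,3S)-2-methyl-3-[(2S)-5-oxo-2,5-dihydrofuran-2-yl]oxiran-2-yl}hex-3-enal | O=CC/C(COCc1ccc(OC)cc1)=C\CC[C@@]1(C)O[C@H]1[C@H]2OC(=O)C=C2 | intermediate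
20 | bis(diiodosamarium) C8 alkoxide C11 enolate of 21 (trivalent samarium, formed in the flask) | C1=C(O[Sm](I)I)O[C@H]2[C@H]1[C@H](O[Sm](I)I)C/C(COCc3ccc(OC)cc3)=C\CC[C@@]1(C)O[C@@H]21 | intermediate
21 | (4R,5S,6S,7R,8R)-4,5-epoxy-8-hydroxy-14-(4-methoxybenzyloxy)germacr-1(10)-en-12,6-olide | C1C(=O)O[C@H]2[C@H]1[C@H](O)C/C(COCc3ccc(OC)cc3)=C\CC[C@@]1(C)O[C@@H]21 | intermediate
22 | 8-O-triethylsilyl ether of 21 | C1C(=O)O[C@H]2[C@H]1[C@H](O[Si](CC)(CC)CC)C/C(COCc3ccc(OC)cc3)=C\CC[C@@]1(C)O[C@@H]21 | intermediate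
23 | lithium enolate of 22 (formed in the flask) | C1=C(O[Li])O[C@H]2[C@H]1[C@H](O[Si](CC)(CC)CC)C/C(COCc3ccc(OC)cc3)=C\CC[C@@]1(C)O[C@@H]21 | intermediate
24 | 11-(dimethylaminomethyl) derivative of 22 (C11 epimers) | CN(C)CC1C(=O)O[C@H]2[C@H]1[C@H](O[Si](CC)(CC)CC)C/C(COCc3ccc(OC)cc3)=C\CC[C@@]1(C)O[C@@H]21 | intermediate
25 | trimethylammonium iodide of 24 (formed in the flask) | C[N+](C)(C)CC1C(=O)O[C@H]2[C@H]1[C@H](O[Si](CC)(CC)CC)C/C(COCc3ccc(OC)cc3)=C\CC[C@@]1(C)O[C@@H]21.[I-] | intermediate
26 | 8-O-triethylsilyl ether of 27 | C=C1C(=O)O[C@H]2[C@H]1[C@H](O[Si](CC)(CC)CC)C/C(COCc3ccc(OC)cc3)=C\CC[C@@]1(C)O[C@@H]21 | intermediate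
27 | (4R,5S,6S,7R,8R)-4,5-epoxy-8-hydroxy-14-(4-methoxybenzyloxy)germacra-1(10),11(13)-dien-12,6-olide | C=C1C(=O)O[C@H]2[C@H]1[C@H](O)C/C(COCc3ccc(OC)cc3)=C\CC[C@@]1(C)O[C@@H]21 | intermediate
28 | (4R,5S,6S,7R,8R)-4,5-epoxy-14-(4-methoxybenzyloxy)-8-(3-methylbutanoyloxy)germacra-1(10),11(13)-dien-12,6-olide | C=C1C(=O)O[C@H]2[C@H]1[C@H](OC(=O)CC(C)C)C/C(COCc3ccc(OC)cc3)=C\CC[C@@]1(C)O[C@@H]21 | intermediate
29 | (4R,5S,6S,7R,8R)-4,5-epoxy-14-hydroxy-8-(3-methylbutanoyloxy)germacra-1(10),11(13)-dien-12,6-olide | C=C1C(=O)O[C@H]2[C@H]1[C@H](OC(=O)CC(C)C)C/C(CO)=C\CC[C@@]1(C)O[C@@H]21 | intermediate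
30 | CNP0260081.1 | C=C1C(=O)O[C@H]2[C@H]1[C@H](OC(=O)CC(C)C)C/C(C=O)=C\CC[C@@]1(C)O[C@@H]21 | target

**Step count**

Total steps: 21. Longest linear sequence: 20 steps (nerol 4 to 30, steps 2–21); step 1 is the side branch to phosphonate 3.

**Steps most likely to fail**

1. Step 14 (the proposed new method).
   - What may go wrong: the ketyl may dimerise or be reduced further before the slow ten-membered closure; electron transfer may go to the butenolide, with loss of the C6–O bond and opening of the epoxide; the facial selectivity at C7 and C8 may be poor.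

2. Step 10.
   - What may go wrong: poor facial selectivity at C6 in the addition to the epoxy aldehyde.
   - Fallback: reagent-controlled reduction in place of substrate-controlled addition. It sets out from 13 and comes back at 15.
   - The acetylide is added as before and the crude mixture of 15 and its C6 epimer F1 is oxidised (Dess–Martin periodinane, NaHCO3) to the ynone F2.
   - Midland reduction of F2 with (R)-Alpine-Borane, the enantiomer that the usual model (alkyne as the small group) assigns to the 6S carbinol, returns 15.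

3. Step 5.
   - What may go wrong: incomplete E selectivity in the olefination and difficult separation of the olefin isomers, which would carry the wrong C1=C10 geometry into the ring closure.
   - Fallback: Wittig reaction of an α-branched stabilised ylide, a class that is reliably E-selective. It sets out from 2 and comes back at 9.
   - Iodide 2 alkylates ethyl (triphenylphosphoranylidene)acetate (EtOAc, reflux) to the phosphonium iodide F3.
   - Aqueous NaOH gives the ylide F4, which reacts with aldehyde 8 (toluene, 80 °C) to give 9.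

**Further compounds**

F1 | step 10 | (4R)-carbinol, the C6 epimer of 15 | CC(C)(C)[Si](C)(C)OCC/C(COCc1ccc(OC)cc1)=C\CC[C@@]1(C)O[C@H]1[C@@H](C#CC(=O)OCC)O
F2 | step 10 | ethyl 4-oxobut-2-ynoate (ynone) corresponding to 15 | CC(C)(C)[Si](C)(C)OCC/C(COCc1ccc(OC)cc1)=C\CC[C@@]1(C)O[C@H]1C(=O)C#CC(=O)OCC
F3 | step 5 | [4-(tert-butyldimethylsilyloxy)-1-ethoxy-1-oxobutan-2-yl]triphenylphosphonium iodide | CCOC(=O)C(CCO[Si](C)(C)C(C)(C)C)[P+](c1ccccc1)(c1ccccc1)c1ccccc1.[I-]
F4 | step 5 | ethyl 4-(tert-butyldimethylsilyloxy)-2-(triphenylphosphoranylidene)butanoate | CCOC(=O)C(CCO[Si](C)(C)C(C)(C)C)=P(c1ccccc1)(c1ccccc1)c1ccccc1
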